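Which stands higher at the end, X or J.X, and how much X survives? The quick reckoning starts from how much J is charged beyond L.

the same everywhere: L 14 mM; G 14.0 mM; D 2.1 mM; time 80 min

| run | J |
|---|---|
| ochre | 22.0 mM |
| red | 17.0 mM |

    L + J + D → D + X (k1 = 7330 /M²/min)
    G + J + D → D + E (k2 = 212 /M²/min)
    G + D → G.D (k3 = 2.74 /M/min)
    J + X → J.X (k4 = 3.75 /M/min)

* which of the two there is more of at the end, ochre (J.X / X)
* which of the two there is more of at the end, red (J.X / X)
* X at the end, in percent of the L charged, ochre
* X at the end, in percent of the L charged, red

Step 1 spends one J on each X, and step 4 spends a further J on that X. The zero of the scale is therefore a charge with c_J equal to c_L, the J that step 1 takes to turn the charged L into X. The measure is spare J, the charge of J minus the charge of L. If L is fully turned over, J is finished and step 2 takes none, each spare J ends as one J.X: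

c_J.X = spare J, and c_X = charged c_L − spare J

ochre: spare J 8.00 mM, so X 42.9% and J.X 57.1%

red: spare J 3.00 mM, so X 78.6% and J.X 21.4%

This reckoning therefore calls J.X ahead in ochre and X ahead in red, with full turnover of L assumed and not tested.

The forecast gives J.X ahead in ochre with 47% X, and X ahead in red with 55% X, reasoning “with only 3 mM spare J in red some L stays unconverted”. The two part on red, at 78.6% here against 55% there.

Ochre ends with 40.2% X and 52.4% J.X, red with 51.0% X and 31.9% J.X. In red, X is made 5.64 times as fast as it is used up at 2.75 min, but at 80.0 min making runs at 0.0993 of the using-up. By then 17.2% of the L still stands in red. Spare J put X 2.7 percentage points above the flask in ochre and 28 points above it in red. A neighbour of red charged with 68 mM of J has spare J of 54.0 mM, more than the 14 mM of L, so the subtraction for c_X falls below zero, and that flask ends with 0% X and >99.9% J.X.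

The constants were drawn at random within sensible limits; the flask was simulated.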